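**Retrosynthetic overview**
1. The target comes from the methyl ester of the same dihydrobenzofuran by ester-to-allylic-alcohol reduction (last step).
2. The dihydrofuran ring is the only ring made (both benzene rings are bought). It is closed late by enantioselective O–H addition of a phenol across an o-hydroxy-α-methylstilbene; the new C2–O bond fixes C2 and C3 together.
3. The stilbene comes from an alkenyl boronate and methyl 5-iodoferulate (Suzuki–Miyaura).
4. The alkenyl boronate comes from an aryl propyne, made from 4-iodoveratrole and propyne; the iodoferulate comes from 5-iodovanillin and a stabilised ylide.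

Assumption: the sense of induction of the new acid-catalysed cyclisation cannot be predicted with certainty, so the catalyst antipode giving (2S,3S) is fixed by one small-scale test (both antipodes come from (R)- or (S)-BINOL) and is written below as IDPi-1.

**Route**

Step 1
Reactants: 1 4-iodo-1,2-dimethoxybenzene; 2 propyne
Product: 3 1,2-dimethoxy-4-(prop-1-yn-1-yl)benzene
Conditions: PdCl2(PPh3)2 (2 mol %), CuI (4 mol %), Et3N, THF, propyne (1.5 equiv), rt
Reagents that add atoms: none
Why: Sonogashira coupling of an aryl iodide with a terminal alkyne is fast at room temperature, and the methyl ethers are inert.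

Step 2
Reactants: 3 1,2-dimethoxy-4-(prop-1-yn-1-yl)benzene
Product: 4 2-[(Z)-1-(3,4-dimethoxyphenyl)prop-1-en-2-yl]-4,4,5,5-tetramethyl-1,3,2-dioxaborolane (aryl trans to boron)
Conditions: CuCl (5 mol %), P(p-tol)3 (6 mol %), NaOt-Bu (10 mol %), B2pin2 (1.1 equiv), MeOH (2 equiv), THF, rt
Reagents that add atoms: bis(pinacolato)diboron (B2pin2), CC1(C)OB(OC1(C)C)B1OC(C)(C)C(C)(C)O1
Why: Copper-boryl-catalysed syn-hydroboration (protoboration) of an aryl alkyl alkyne puts boron on the methyl-bearing carbon and hydrogen on the aryl-bearing carbon from the same side, which fixes the aryl group trans to boron.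

Step 3
Reactants: 5 4-hydroxy-3-iodo-5-methoxybenzaldehyde (5-iodovanillin); 6 methyl (triphenylphosphoranylidene)acetate
Product: 7 methyl (E)-3-(4-hydroxy-3-iodo-5-methoxyphenyl)prop-2-enoate
Conditions: PhMe, 90 °C (1.3 equiv of ylide)
Reagents that add atoms: none
Why: Wittig olefination with a stabilised ylide gives the (E)-cinnamate selectively and tolerates the free phenol and the aryl iodide.

Step 4
Reactants: 4 2-[(Z)-1-(3,4-dimethoxyphenyl)prop-1-en-2-yl]-4,4,5,5-tetramethyl-1,3,2-dioxaborolane; 7 methyl (E)-3-(4-hydroxy-3-iodo-5-methoxyphenyl)prop-2-enoate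
Product: 8 methyl (E)-3-{3-[(E)-1-(3,4-dimethoxyphenyl)prop-1-en-2-yl]-4-hydroxy-5-methoxyphenyl}prop-2-enoate
Conditions: Pd(OAc)2 (2 mol %), SPhos (4 mol %), K3PO4 (3 equiv), THF/H2O 10:1, 50 °C
Reagents that add atoms: none
Why: Suzuki–Miyaura coupling of an aryl iodide with an alkenyl boronate goes with retention of alkene geometry (the two aryl groups end up trans), and the free phenol and methyl ester survive mild phosphate base at 50 °C.

Step 5
Reactants: 8 methyl (E)-3-{3-[(E)-1-(3,4-dimethoxyphenyl)prop-1-en-2-yl]-4-hydroxy-5-methoxyphenyl}prop-2-enoate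
Product: 10 methyl (E)-3-[(2S,3S)-2-(3,4-dimethoxyphenyl)-7-methoxy-3-methyl-2,3-dihydro-1-benzofuran-5-yl]prop-2-enoate, via benzylic cation 9 (not isolated)
Conditions: IDPi-1 (5 mol %, the enantiomer found by test to give (2S,3S)-10; imidodiphosphorimidate Brønsted acid from two 3,3'-bis[3,5-bis(trifluoromethyl)phenyl]-BINOL units with an N-triflyl core), PhMe (0.05 M), −20 °C, 72 h
Reagents that add atoms: none
Why: Proposed new method: catalytic asymmetric 5-endo hydroalkoxylation of an o-hydroxy-α-methylstilbene by a confined chiral Brønsted acid, in which the acid, hydrogen-bonded to the phenol, protonates the anethole-like alkene face-selectively at the methyl-bearing carbon (setting C3) to give the para-methoxy-stabilised benzylic cation 9 as a contact ion pair in the chiral pocket, and the phenol oxygen then closes onto C2 on the face that places the aryl group trans to the C3 methyl (less hindered, and also the thermodynamic isomer because C2–O ionisation is reversible under acid) while the anion takes back the phenol proton, so the C–O bond formation sets C2 and gives (2S,3S); the closest known reaction types are IDPi-catalysed asymmetric intramolecular hydroalkoxylation of alkenes (5-exo, one stereocentre) and the racemic acid-mediated cyclisation of 2-hydroxystilbenes to 2-aryl-2,3-dihydrobenzofurans.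

Step 6
Reactants: 10 methyl (E)-3-[(2S,3S)-2-(3,4-dimethoxyphenyl)-7-methoxy-3-methyl-2,3-dihydro-1-benzofuran-5-yl]prop-2-enoate
Product: 11 (E)-3-[(2S,3S)-2-(3,4-dimethoxyphenyl)-7-methoxy-3-methyl-2,3-dihydro-1-benzofuran-5-yl]prop-2-en-1-ol
Conditions: i-Bu2AlH (2.5 equiv), CH2Cl2, −78 °C; aq. potassium sodium tartrate
Reagents that add atoms: none
Why: DIBAL-H 1,2-reduction of an α,β-unsaturated ester at low temperature gives the (E)-allylic alcohol without touching the alkene, the aryl ethers, the benzylic ring ether or the two stereocentres.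

**Compound list**
1 | 4-iodo-1,2-dimethoxybenzene (4-iodoveratrole) | COc1ccc(I)cc1OC | starting material
2 | propyne | CC#C | starting material
3 | 1,2-dimethoxy-4-(prop-1-yn-1-yl)benzene | CC#Cc1ccc(OC)c(OC)c1 | intermediate
4 | 2-[(Z)-1-(3,4-dimethoxyphenyl)prop-1-en-2-yl]-4,4,5,5-tetramethyl-1,3,2-dioxaborolane (aryl trans to boron) | C/C(B1OC(C)(C)C(C)(C)O1)=C\c1ccc(OC)c(OC)c1 | intermediate
5 | 4-hydroxy-3-iodo-5-methoxybenzaldehyde (5-iodovanillin) | COc1cc(C=O)cc(I)c1O | starting material
6 | methyl (triphenylphosphoranylidene)acetate | COC(=O)C=P(c1ccccc1)(c1ccccc1)c1ccccc1 | starting material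
7 | methyl (E)-3-(4-hydroxy-3-iodo-5-methoxyphenyl)prop-2-enoate | COC(=O)/C=C/c1cc(I)c(O)c(OC)c1 | intermediate
8 | methyl (E)-3-{3-[(E)-1-(3,4-dimethoxyphenyl)prop-1-en-2-yl]-4-hydroxy-5-methoxyphenyl}prop-2-enoate | COC(=O)/C=C/c1cc(OC)c(O)c(c1)/C(C)=C/c1ccc(OC)c(OC)c1 | intermediate
9 | benzylic cation from protonation of 8 at the methyl-bearing alkene carbon, with the new C–H stereocentre as at C3 of 10 (contact ion pair with the IDPi anion; not isolated) | COC(=O)/C=C/c1cc(OC)c(O)c(c1)[C@@H]([CH+]c1ccc(OC)c(OC)c1)C | intermediate
10 | methyl (E)-3-[(2S,3S)-2-(3,4-dimethoxyphenyl)-7-methoxy-3-methyl-2,3-dihydro-1-benzofuran-5-yl]prop-2-enoate | COc1ccc([C@H]2Oc3c(OC)cc(/C=C/C(=O)OC)cc3[C@@H]2C)cc1OC | intermediate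
11 | (E)-3-[(2S,3S)-2-(3,4-dimethoxyphenyl)-7-methoxy-3-methyl-2,3-dihydro-1-benzofuran-5-yl]prop-2-en-1-ol (2,3-trans) | COc1ccc([C@H]2Oc3c(OC)cc(/C=C/CO)cc3[C@@H]2C)cc1OC | target

**Step count and risks**
Total steps: 6. Longest linear sequence: 5 (steps 1, 2, 4, 5, 6); step 3 is a one-step side branch.

Three steps most likely to fail:

Step 5 (the new reaction). The risks are:
- competing protonation at the other alkene carbon, which gives an o-hydroxybenzyl-type cation that cannot cyclise and may dimerise;
- catalyst inhibition by the ester carbonyl;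
- erosion of ee through reversible ring opening and re-protonation;
- a modest trans:cis ratio at low conversion.

Dilution, low temperature and a more acidic IDPi (perfluoroaryl-sulfonyl core) are the first adjustments. The fallback sets out from 8 and changes the source of chirality from catalyst control to separation. An achiral strong acid (TfOH, 5 mol %, CH2Cl2, 0 °C) cyclises 8 under thermodynamic control to the racemic trans-dihydrobenzofuran ester F1. Preparative supercritical-fluid chromatography on an amylose tris(3,5-dimethylphenylcarbamate) phase then gives the (2S,3S) enantiomer, and the sequence comes back to the route at 10.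

Step 4. The hindered, α-substituted alkenyl boronate may transmetalate slowly or protodeborylate, and the acrylate in 7 can divert aryl-palladium by Heck-type insertion or oligomerise under base. The fallback sets out from 4 (with 5) and moves the olefination after the coupling. Suzuki–Miyaura coupling of 4 with 5-iodovanillin 5 itself (unprotected 5-halovanillins are well-behaved partners) gives 3-[(E)-1-(3,4-dimethoxyphenyl)prop-1-en-2-yl]-4-hydroxy-5-methoxybenzaldehyde F2. Wittig olefination of F2 with 6 (PhMe, 90 °C) comes back to the route at 8.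

Step 2. With the electron-rich aryl group the boron regioselectivity may fall, and the regioisomeric boronate is hard to remove. The fallback sets out from 3 (with 7) and bypasses the boronate. Palladium-catalysed reductive syn-hydroarylation of alkyne 3 with iodide 7 (Pd(OAc)2, PPh3, HCO2K, DMF, 60 °C) is used instead. Here the regiochemistry is set by carbopalladation, which places the incoming aryl group on the less hindered methyl-bearing carbon, and formate then reduces the alkenyl-palladium with retention. It comes back to the route at 8 and makes no new compound, F0.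

**Further compounds**
F1 | step 5 | racemic trans methyl (E)-3-[2-(3,4-dimethoxyphenyl)-7-methoxy-3-methyl-2,3-dihydro-1-benzofuran-5-yl]prop-2-enoate (1:1 mixture of the 2S,3S and 2R,3R enantiomers) | COc1ccc([C@H]2Oc3c(OC)cc(/C=C/C(=O)OC)cc3[C@@H]2C)cc1OC.COc1ccc([C@@H]2Oc3c(OC)cc(/C=C/C(=O)OC)cc3[C@H]2C)cc1OC
F2 | step 4 | 3-[(E)-1-(3,4-dimethoxyphenyl)prop-1-en-2-yl]-4-hydroxy-5-methoxybenzaldehyde | O=Cc1cc(OC)c(O)c(c1)/C(C)=C/c1ccc(OC)c(OC)c1
F0 | step 2 | none | none
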